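## The problem

Target 30 is a tetracycle: a fully substituted benzene ring (ring A) carries a 2,2-dimethyl-2H-pyran on one edge and a cis-fused cyclobutane/cyclopentane pair (a cyclobuta[a]indane) on the other. Locants used throughout: C1 (CH bearing the catechol), C2 (CMe2), C2a and C7b (ring-fusion CH, C7b on ring A), C3 (benzylic CH2), C3a–C7a (ring A; OMe on C4, pyran oxygen on C6, pyran carbon on C7); pyran atoms are primed (O1′, C2′, C3′, C4′).

The three stereocentres C1, C2a and C7b are contiguous on the four-membered ring and nothing else is stereogenic, so absolute configuration must be brought in at one of them. C2a and C7b control each other completely, since a four/five ring fusion can only be cis. C1 is independent, but the catechol lies trans to ring A on the convex face, which any reagent or radical trap will prefer once the bicycle exists.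

The periphery is fragile. The catechol is oxidised under basic aerobic conditions. The electron-rich chromene alkene is sensitive to acid and hydrogenation and would compete with any other styrene in an addition step. Only one of the three phloroglucinol-type oxygens is a methyl ether.

The feature that makes the plan possible is that the shared bond C2a–C7b is a transannular bond of the seven-membered ring C7a–C7b–C1–C2–C2a–C3–C3a. If that ring is made first, with a C1=C7b styrene bond and a leaving group on C2a, one bond from C7b to C2a closes both carbocycles, and the reagent that makes C7b nucleophilic can leave a handle for the catechol on C1. The open points are the electrophilic carbon C2a (secondary, next to CMe2) and the order in which chromene and catechol are unveiled.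

## Retrosynthesis

**Chromene and catechol last (30 ⇐ 28).** The C3′=C4′ alkene and the two phenols are taken back to chromanone bis-pivalate 28. No skeletal bond is cut. The chromene would be a second cis-styrene in the key step and the free catechol would not survive base or photoredox conditions, so both are carried masked. The forward step needs one hydride reagent to reduce the ketone and cleave both esters, then acid to dehydrate the doubly oxygen-stabilised benzylic alcohol 29.

**C1–aryl bond (28 ⇐ 25 + 27).** Cutting this bond removes a whole arene and leaves cyclobutyl trifluoroborate 25 and aryl bromide 27 (from 4-bromocatechol 26). The alternative, carrying the aryl group through ring construction, would make C1 a fourth substituent on the reacting alkene. As a late radical coupling, C1 is set by the bicycle itself, because the planar radical is trapped on the convex face.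

**Boron exchange and unmasking (25 ⇐ 23).** Trifluoroborate 25 comes from pinacol boronate ketal 23 by ketal hydrolysis (keto boronate 24) and fluoride exchange. The ketal is needed only for the key step and is removed immediately after it.

**Transannular bond C2a–C7b (23 ⇐ 21 + 22).** This is the central cut. Breaking C2a–C7b and C1–B opens both carbocycles to benzocycloheptenyl mesylate 21 and bis(pinacolato)diboron 22. Three stereocentres and two rings become one carbinol stereocentre and a cis ring alkene. A stepwise closure of either ring alone would need a separate way to make C7b nucleophilic and a separate way to put functionality on C1. The forward reaction asks a copper boryl species to add across C1=C7b (copper on benzylic C7b), and the C–Cu bond to displace the C2a sulfonate with inversion.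

**Mask and leaving group (21 ⇐ 20 ⇐ 19).** The dioxolane of 21 protects the enolisable chromanone from stoichiometric alkoxide and copper boryl species. It is installed last, on keto mesylate 20, so that this acid-labile ketal of an electron-rich aryl ketone passes through as few operations as possible. 20 is the mesylate of alcohol 19.

**Ring alkene C1=C7b (19 ⇐ 18).** Ring-closing metathesis of diene 18 forms the seven-membered ring. The ring enforces the cis geometry on which the C1 outcome of the key step depends. Both alkene partners are monosubstituted, and the free alcohol is tolerated.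

**C2–C2a bond and the only reagent-controlled stereocentre (18 ⇐ 13 + 14).** Cutting between the carbinol and CMe2 gives arylacetaldehyde 13 and prenyl bromide 14. The forward reaction is an asymmetric tert-prenylation through prenyldiisopinocampheylborane 16. It must deliver the (S)-carbinol, which becomes C2a after inversion.

**Vinyl before aldehyde (13 ⇐ 12 ⇐ 11 ⇐ 10).** The C7a–vinyl bond is made by cross-coupling of aryl triflate 11, and the aldehyde is released from diol 12 afterwards. Vinylating after the prenylation looks shorter, but the aryl–palladium intermediate would then face a pendant terminal alkene and could close a six-membered ring by intramolecular Heck reaction. In 11 the future aldehyde is an inert diol, obtained by dihydroxylation of allyl triflate 10.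

**Carbon on C3a and oxygen-to-carbon exchange at C7a (10 ⇐ 9 ⇐ 7 ⇐ 5 + 6).** An aromatic Claisen rearrangement of allyl ether 7 moves three carbons to the only free ortho position and frees the phenol of 9 for triflation to 10. One oxygen of phloroglucinol thus becomes the site of the C7a–C7b bond. Ether 7 comes from phenol 5 and allyl bromide 6.

**Ring A and pyranone (5 ⇐ 4 ⇐ 1 + 2).** Acylation/oxa-Michael closure of phloroglucinol 1 with 3-methylbut-2-enoic acid 2 gives chromanone 4 in one step. The chelated 5-hydroxyl then allows selective methylation of the other phenol to 5.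

## Roads not taken

**Alternative 1:** Ring A is cut at C7–C7a and built last. A bicyclic cyclopentanone carrying a 3,5-dioxo ester chain on C3a (A2) would undergo aldol closure of the chain's terminal methylene onto the C7a carbonyl under mild base. Dehydration and enolisation would give resorcylate A1.
- Merits: the key step follows well-known polyketide-type aromatisation and needs no metal. The catechol-bearing carbon is already in place. The two phenols of A1 are differentiated by chelation to the ester.
- Weak points: the stereochemical problem is only moved, since A2 already holds all three stereocentres and its enantioselective assembly is left open. A2 is a polycarbonyl compound that can lactonise to a pyranone or close through the wrong methylene. The C7 ester of A1 must still be turned into the three-carbon pyran bridge.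
- Comparison: this road is better in that its key step is precedented and it avoids a late cross-coupling. The chosen plan sets against it that ring A and the pyranone come from 1 and 2 in one step, and that one reliably set carbinol is relayed into all three ring stereocentres in the same step that forms both rings.

**Alternative 2:** The C7a–C7b bond is cut. Aryl triflate A4 carries a cyclobutane from the terpene chiral pool, attached through C3. Zerovalent palladium (from Pd(OAc)2, tricyclohexylphosphine and caesium pivalate) would insert into the C7a–OTf bond and arylate the cyclobutane C–H bond cis to the tether, giving all-cis ester A3.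
- Merits: absolute configuration comes from the chiral pool without an asymmetric reagent. Intramolecular C(sp3)–H arylation through a six-membered palladacycle is an established reaction type, closer to precedent than the transannular step of the chosen plan. The concave C1 ester can be corrected later by a radical decarboxylative arylation.
- Weak points: the methyl C–H bonds of C2 compete with the ring methylene. The triflate is flanked on both sides, and in A4 the chromene is already present under palladium at high temperature. Attaching the cyclobutylmethyl unit to the crowded C3a position is a further unsolved bond. The key step forms one bond and one ring only.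
- Comparison: this road is at least as good in stereochemical economy and in precedent for its key step. The chosen plan sets against it the shorter access to the pentasubstituted arene, the closure of two rings at once, and the arrival of the C1 handle on the correct face in the same step.

**Alternative 3:** The C2–C2a bond is cut by ring contraction. Blue-light photolysis of trans-diaryl 2-diazocyclopentanone A6 in methanol would expel N2, shift C2 to the carbene carbon and give cyclobutane ester A5.
- Merits: the Wolff contraction of 2-diazocyclopentanones is the best-precedented key step of all four roads. Diazo transfer is regiochemically unambiguous because the other α-carbon is quaternary. Both aryl groups are in place early, and their trans relation is the thermodynamic one on a cyclopentanone.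
- Weak points: the new C2a centre is set by protonation and is epimerisable next to the ester, yet the needed isomer is the cis, less stable one. The cyclopentane must still be closed by acylation onto ring A and the resulting C3 ketone removed, in the presence of an acid-sensitive chromene. An enantioselective route to A6 is a separate problem. The carbene may react with the electron-rich arenes.
- Comparison: this road is better in precedent and avoids a late coupling. The chosen plan sets against it that it needs no post-cyclisation ring closure or deoxygenation and sets the stereotriad in one event instead of three.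

Key step: step 13

Remark on the chemistry: the facial preference of prenyldiisopinocampheylborane is assumed to follow that of the parent allyl reagent, so the reagent derived from (−)-α-pinene should attack the Re face of aldehyde 13 and give the (S)-carbinol.

## Route

Step 1
Reactants: 1 phloroglucinol; 2 3-methylbut-2-enoic acid
Product: 4 5,7-dihydroxy-2,2-dimethylchroman-4-one, via acylphloroglucinol enone 3 (not isolated)
Conditions: P2O5, MeSO3H, 70 °C
Reagents that add atoms: none
Why: Friedel–Crafts acylation of the symmetrical triol followed by intramolecular oxa-Michael addition of an ortho phenol to the enone; symmetry of 1 removes any regiochemical question.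

Step 2
Reactants: 4 5,7-dihydroxy-2,2-dimethylchroman-4-one
Product: 5 5-hydroxy-7-methoxy-2,2-dimethylchroman-4-one
Conditions: MeI (1.05 equiv), K2CO3, acetone, 56 °C
Reagents that add atoms: iodomethane, CI
Why: Williamson etherification; the 5-hydroxyl is hydrogen-bonded to the carbonyl and much less nucleophilic, so the 7-hydroxyl should be methylated selectively.

Step 3
Reactants: 5 5-hydroxy-7-methoxy-2,2-dimethylchroman-4-one; 6 allyl bromide
Product: 7 5-(allyloxy)-7-methoxy-2,2-dimethylchroman-4-one
Conditions: K2CO3, DMF, 60 °C
Reagents that add atoms: none
Why: O-allylation of the chelated phenol under more forcing Williamson conditions.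

Step 4
Reactants: 7 5-(allyloxy)-7-methoxy-2,2-dimethylchroman-4-one
Product: 9 6-allyl-5-hydroxy-7-methoxy-2,2-dimethylchroman-4-one, via Claisen dienone 8 (not isolated)
Conditions: PhNEt2, 190 °C
Reagents that add atoms: none
Why: aromatic Claisen rearrangement; the only ortho position bearing hydrogen is C6, and tautomerisation of the dienone restores the chelated phenol.

Step 5
Reactants: 9 6-allyl-5-hydroxy-7-methoxy-2,2-dimethylchroman-4-one
Product: 10 6-allyl-7-methoxy-2,2-dimethyl-4-oxochroman-5-yl trifluoromethanesulfonate
Conditions: Tf2O, pyridine, CH2Cl2, 0 → 25 °C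
Reagents that add atoms: trifluoromethanesulfonic anhydride, O=S(=O)(OS(=O)(=O)C(F)(F)F)C(F)(F)F
Why: O-sulfonylation of a phenol; it turns the phloroglucinol oxygen at future C7a into a cross-coupling handle.

Step 6
Reactants: 10 6-allyl-7-methoxy-2,2-dimethyl-4-oxochroman-5-yl trifluoromethanesulfonate
Product: 11 6-(2,3-dihydroxypropyl)-7-methoxy-2,2-dimethyl-4-oxochroman-5-yl trifluoromethanesulfonate (racemic carbinol)
Conditions: OsO4 (cat.), NMO, acetone/H2O, 25 °C
Reagents that add atoms: N-methylmorpholine N-oxide, C[N+]1([O-])CCOCC1; water, O
Why: catalytic syn-dihydroxylation of the only alkene; the diol stores the future aldehyde in a form that is inert to palladium and base, and its stereocentre is lost in step 8.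

Step 7
Reactants: 11 6-(2,3-dihydroxypropyl)-7-methoxy-2,2-dimethyl-4-oxochroman-5-yl trifluoromethanesulfonate
Product: 12 6-(2,3-dihydroxypropyl)-7-methoxy-2,2-dimethyl-5-vinylchroman-4-one
Conditions: CH2=CH–B(pin), Pd(OAc)2, SPhos (2-dicyclohexylphosphino-2′,6′-dimethoxybiphenyl), K3PO4, THF/H2O, 65 °C
Reagents that add atoms: 4,4,5,5-tetramethyl-2-vinyl-1,3,2-dioxaborolane, C=CB1OC(C)(C)C(C)(C)O1
Why: Suzuki–Miyaura vinylation of an aryl triflate with a bulky biarylphosphine suited to doubly ortho-substituted electrophiles; no pendant alkene is present, so no intramolecular Heck pathway exists.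

Step 8
Reactants: 12 6-(2,3-dihydroxypropyl)-7-methoxy-2,2-dimethyl-5-vinylchroman-4-one
Product: 13 2-(7-methoxy-2,2-dimethyl-4-oxo-5-vinylchroman-6-yl)acetaldehyde
Conditions: NaIO4, NaHCO3, THF/H2O, 0 °C; crude aldehyde used at once
Reagents that add atoms: none
Why: periodate glycol cleavage under buffered, neutral conditions, which leaves the styrene and ketone untouched and avoids exposing the enolisable arylacetaldehyde to base or chromatography.

Step 9
Reactants: 13 2-(7-methoxy-2,2-dimethyl-4-oxo-5-vinylchroman-6-yl)acetaldehyde; 14 1-bromo-3-methylbut-2-ene
Product: 18 6-[(2S)-2-hydroxy-3,3-dimethylpent-4-en-1-yl]-7-methoxy-2,2-dimethyl-5-vinylchroman-4-one, via prenylmagnesium bromide 15 (not isolated), via prenyldiisopinocampheylborane 16 (not isolated), via borinate ester 17 (not isolated)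
Conditions: 14, Mg, THF, 0 °C; (+)-Ipc2BOMe [from (−)-α-pinene], Et2O, −78 → 25 °C; 13, −78 °C; NaOH, H2O2, 0 °C
Reagents that add atoms: none
Why: asymmetric allylboration (tert-prenylation) through a closed chair transition state with allylic transposition, which places CMe2 next to the carbinol; the isopinocampheyl groups from (−)-α-pinene should direct attack to the Re face and set the (S)-carbinol, and the deactivated aryl ketone does not react at −78 °C.

Step 10
Reactants: 18 6-[(2S)-2-hydroxy-3,3-dimethylpent-4-en-1-yl]-7-methoxy-2,2-dimethyl-5-vinylchroman-4-one
Product: 19 (2aS)-benzocycloheptenol ketone (chromanone bridged C7a–C7bH=C1H–C2Me2–C2aH(OH)–C3H2–C3a; cis ring alkene)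
Conditions: second-generation Grubbs catalyst (5 mol%), toluene (0.005 M), 80 °C
Reagents that add atoms: none
Why: ring-closing metathesis of two monosubstituted alkenes to a benzo-fused seven-membered ring, driven by loss of ethene; the ring enforces the cis alkene.

Step 11
Reactants: 19 (2aS)-benzocycloheptenol ketone
Product: 20 (2aS)-benzocycloheptenyl methanesulfonate ketone
Conditions: MsCl, Et3N, CH2Cl2, 0 °C
Reagents that add atoms: methanesulfonyl chloride, CS(=O)(=O)Cl
Why: sulfonylation of a secondary alcohol via the sulfene, with retention at carbon.

Step 12
Reactants: 20 (2aS)-benzocycloheptenyl methanesulfonate ketone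
Product: 21 (2aS)-benzocycloheptenyl methanesulfonate with the C4′ ketone as its ethylene ketal
Conditions: (TMSOCH2)2, TMSOTf (cat.), CH2Cl2, −78 → −20 °C; Et3N quench
Reagents that add atoms: 1,2-bis(trimethylsilyloxy)ethane, C[Si](C)(C)OCCO[Si](C)(C)C
Why: silyl-transfer ketalisation, driven irreversibly by formation of hexamethyldisiloxane, which is the method of choice for conjugated, deactivated ketones; aprotic low-temperature conditions spare the mesylate and the alkene.

Step 13
Reactants: 21 (2aS)-benzocycloheptenyl methanesulfonate ethylene ketal; 22 bis(pinacolato)diboron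
Product: 23 (1S,2aS,7bS)-cis-fused cyclobuta[a]indane pinacol boronate ethylene ketal (Bpin on C1, trans to ring A)
Conditions: CuCl (10 mol%), 1,3-bis(diphenylphosphino)propane (10 mol%), KOtBu (1.2 equiv, premixed with 22), THF, 30 °C
Reagents that add atoms: none
Why: Proposed new method: a phosphine-ligated monovalent copper boryl species (from CuCl, KOtBu and 22) should add syn across the cis C1=C7b styrene bond of 21 with boron on C1 and copper on benzylic C7b, and the C7b–Cu bond should then displace the C2a mesylate from the rear to form C2a–C7b; the closest known reaction type is the copper-catalysed borylative cyclisation of acyclic (Z)-homoallylic sulfonates to trans-2-arylcyclobutylboronates, which has not been run across a ring or onto a sulfonate next to a quaternary carbon. The one new bond closes the cyclobutane 4-exo-tet (through C1–C2) and the cyclopentane 5-exo-tet (through C7a–C3a–C3). C2a is set by inversion of the (S)-mesylate and C7b by retention at the C–Cu bond, which together can only give the cis fusion; C1 is set by syn addition to the ring-cis alkene, which leaves boron trans to ring A on the convex face. The step needs copper on the benzylic carbon (secured electronically by ring A), addition on the alkene face anti to the mesylate (the only adduct whose C–Cu bond can reach the rear of C2a–O, and the face left open by the pseudoaxial C2 methyl when the mesylate is equatorial), and substitution faster than E2 loss of mesylate toward the benzylic C3 hydrogens (hence KOtBu is introduced as its adduct with 22, not as free alkoxide). The usual neopentyl retardation should be small, because C2 lies inside the forming ring and its methyl groups point away from the line of attack, while the gem-dimethyl group favours the folded conformer.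

Step 14
Reactants: 23 (1S,2aS,7bS)-pinacol boronate ethylene ketal
Product: 25 potassium (1S,2aS,7bS)-cyclobuta[a]indan-1-yl trifluoroborate with free C4′ ketone, via keto boronate 24 (not isolated)
Conditions: HCl (0.1 M aq), THF, 25 °C; then KHF2, MeOH/H2O, 25 °C
Reagents that add atoms: water, O; potassium hydrogen difluoride, [K+].[F-].F
Why: the dioxolane of an electron-rich aryl ketone hydrolyses in very dilute acid, to which the alkyl pinacol boronate is inert; fluoride exchange then gives the trifluoroborate needed for single-electron transmetalation.

Step 15
Reactants: 26 4-bromobenzene-1,2-diol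
Product: 27 4-bromo-1,2-phenylene bis(2,2-dimethylpropanoate)
Conditions: PivCl, Et3N, DMAP (cat.), CH2Cl2, 0 → 25 °C
Reagents that add atoms: pivaloyl chloride, CC(C)(C)C(=O)Cl
Why: acylation of both phenols; pivalates resist carbonate base and photoredox conditions and are removed by the hydride reagent of the last step.

Step 16
Reactants: 25 potassium cyclobuta[a]indan-1-yl trifluoroborate; 27 4-bromo-1,2-phenylene bis(2,2-dimethylpropanoate)
Product: 28 (1S,2aS,7bR)-1-[3,4-bis(pivaloyloxy)phenyl]cyclobuta[a]indane chromanone
Conditions: NiCl2(MeOCH2CH2OMe) (10 mol%), 4,4′-di-tert-butyl-2,2′-bipyridine, 4CzIPN (3 mol%), Cs2CO3, 1,4-dioxane, blue LEDs, 25 °C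
Reagents that add atoms: none
Why: nickel/photoredox cross-coupling of a secondary alkyltrifluoroborate with an aryl bromide; oxidation by the excited photocatalyst gives the planar C1 cyclobutyl radical, which nickel should capture and arylate on the convex face, trans to ring A, whatever the configuration of the C–B bond.

Step 17
Reactants: 28 (1S,2aS,7bR)-1-[3,4-bis(pivaloyloxy)phenyl]cyclobuta[a]indane chromanone
Product: 30 target, 4-[(1S,2aS,7bR)-4-methoxy-2,2-dimethylcyclobuta[a]indan-1-yl]benzene-1,2-diol bearing the 2,2-dimethyl-2H-pyran fused at C6–C7, via chromanol 29 (not isolated)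
Conditions: LiAlH4, THF, 0 → 25 °C; then HCl (2 M aq), THF, 25 °C, under argon
Reagents that add atoms: none
Why: hydride reduction of the chromanone with reductive cleavage of both aryl pivalates, then acid-promoted E1 dehydration of the ortho/para-oxygen-stabilised benzylic alcohol (the classical chromanone-to-chromene sequence); the C4′ carbinol is transient and no ring stereocentre is touched.

## Compound list

1 | phloroglucinol | Oc1cc(O)cc(O)c1 | starting material
2 | 3-methylbut-2-enoic acid | CC(C)=CC(O)=O | starting material
3 | 3-methyl-1-(2,4,6-trihydroxyphenyl)but-2-en-1-one | CC(C)=CC(=O)c1c(O)cc(O)cc1O | intermediate (not isolated)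
4 | 5,7-dihydroxy-2,2-dimethylchroman-4-one | CC1(C)CC(=O)c2c(O)cc(O)cc2O1 | intermediate
5 | 5-hydroxy-7-methoxy-2,2-dimethylchroman-4-one | COc1cc(O)c2C(=O)CC(C)(C)Oc2c1 | intermediate
6 | allyl bromide | C=CCBr | starting material
7 | 5-(allyloxy)-7-methoxy-2,2-dimethylchroman-4-one | COc1cc(OCC=C)c2C(=O)CC(C)(C)Oc2c1 | intermediate
8 | 6-allyl-7-methoxy-2,2-dimethyl-2,3-dihydrochromene-4,5(6H)-dione (Claisen dienone) | C=CCC1C(OC)=CC2=C(C1=O)C(=O)CC(C)(C)O2 | intermediate (not isolated)
9 | 6-allyl-5-hydroxy-7-methoxy-2,2-dimethylchroman-4-one | COc1cc2OC(C)(C)CC(=O)c2c(O)c1CC=C | intermediate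
10 | 6-allyl-7-methoxy-2,2-dimethyl-4-oxochroman-5-yl trifluoromethanesulfonate | COc1cc2OC(C)(C)CC(=O)c2c(OS(=O)(=O)C(F)(F)F)c1CC=C | intermediate
11 | 6-(2,3-dihydroxypropyl)-7-methoxy-2,2-dimethyl-4-oxochroman-5-yl trifluoromethanesulfonate (racemic) | COc1cc2OC(C)(C)CC(=O)c2c(OS(=O)(=O)C(F)(F)F)c1CC(O)CO | intermediate
12 | 6-(2,3-dihydroxypropyl)-7-methoxy-2,2-dimethyl-5-vinylchroman-4-one (racemic) | COc1cc2OC(C)(C)CC(=O)c2c(C=C)c1CC(O)CO | intermediate
13 | 2-(7-methoxy-2,2-dimethyl-4-oxo-5-vinylchroman-6-yl)acetaldehyde | COc1cc2OC(C)(C)CC(=O)c2c(C=C)c1CC=O | intermediate
14 | 1-bromo-3-methylbut-2-ene | CC(C)=CCBr | starting material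
15 | (3-methylbut-2-en-1-yl)magnesium bromide | CC(C)=CC[Mg]Br | intermediate (not isolated)
16 | B-(3-methylbut-2-en-1-yl)diisopinocampheylborane from (−)-α-pinene | CC(C)=CCB([C@H]1C[C@H]2C[C@@H]([C@@H]1C)C2(C)C)[C@H]1C[C@H]2C[C@@H]([C@@H]1C)C2(C)C | intermediate (not isolated)
17 | diisopinocampheylborinate ester of alcohol 18 | COc1cc2OC(C)(C)CC(=O)c2c(C=C)c1C[C@H](OB([C@H]3C[C@H]4C[C@@H]([C@@H]3C)C4(C)C)[C@H]3C[C@H]4C[C@@H]([C@@H]3C)C4(C)C)C(C)(C)C=C | intermediate (not isolated)
18 | 6-[(2S)-2-hydroxy-3,3-dimethylpent-4-en-1-yl]-7-methoxy-2,2-dimethyl-5-vinylchroman-4-one | COc1cc2OC(C)(C)CC(=O)c2c(C=C)c1C[C@H](O)C(C)(C)C=C | intermediate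
19 | (2aS)-benzocycloheptenol ketone (cis C1=C7b, CMe2 at C2, OH at C2a, chromanone on ring A) | COc1cc2c(c3c1C[C@H](O)C(C)(C)C=C3)C(=O)CC(C)(C)O2 | intermediate
20 | (2aS)-benzocycloheptenyl methanesulfonate ketone | COc1cc2c(c3c1C[C@H](OS(C)(=O)=O)C(C)(C)C=C3)C(=O)CC(C)(C)O2 | intermediate
21 | (2aS)-benzocycloheptenyl methanesulfonate, C4′ ethylene ketal | COc1cc2c(c3c1C[C@H](OS(C)(=O)=O)C(C)(C)C=C3)C4(OCCO4)CC(C)(C)O2 | intermediate
22 | bis(pinacolato)diboron | CC1(C)OB(OC1(C)C)B1OC(C)(C)C(C)(C)O1 | starting material
23 | (1S,2aS,7bS)-cis-fused cyclobuta[a]indane C1 pinacol boronate, C4′ ethylene ketal | COc1cc2c(c3c1C[C@H]1[C@@H]3[C@H](B3OC(C)(C)C(C)(C)O3)C1(C)C)C4(OCCO4)CC(C)(C)O2 | intermediate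
24 | (1S,2aS,7bS)-cyclobuta[a]indane C1 pinacol boronate, C4′ ketone | COc1cc2c(c3c1C[C@H]1[C@@H]3[C@H](B3OC(C)(C)C(C)(C)O3)C1(C)C)C(=O)CC(C)(C)O2 | intermediate (not isolated)
25 | potassium (1S,2aS,7bS)-cyclobuta[a]indan-1-yl trifluoroborate, C4′ ketone | COc1cc2c(c3c1C[C@H]1[C@@H]3[C@H]([B-](F)(F)F)C1(C)C)C(=O)CC(C)(C)O2.[K+] | intermediate
26 | 4-bromobenzene-1,2-diol | Oc1ccc(Br)cc1O | starting material
27 | 4-bromo-1,2-phenylene bis(2,2-dimethylpropanoate) | CC(C)(C)C(=O)Oc1ccc(Br)cc1OC(=O)C(C)(C)C | intermediate
28 | (1S,2aS,7bR)-1-[3,4-bis(pivaloyloxy)phenyl]cyclobuta[a]indane chromanone | COc1cc2c(c3c1C[C@H]1[C@@H]3[C@H](c3ccc(OC(=O)C(C)(C)C)c(OC(=O)C(C)(C)C)c3)C1(C)C)C(=O)CC(C)(C)O2 | intermediate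
29 | (1S,2aS,7bR)-1-(3,4-dihydroxyphenyl)cyclobuta[a]indane chroman-4′-ol (C4′ epimers) | COc1cc2c(c3c1C[C@H]1[C@@H]3[C@H](c3ccc(O)c(O)c3)C1(C)C)C(O)CC(C)(C)O2 | intermediate (not isolated)
30 | target CNP0207533.1, (1S,2aS,7bR) | COc1cc2c(c3c1C[C@H]1[C@@H]3[C@H](c3ccc(O)c(O)c3)C1(C)C)C=CC(C)(C)O2 | target

## Step count and least certain steps

Total steps: 17. Longest linear sequence: 16 (steps 1–14, 16, 17); step 15 is a one-step side branch.

**Step 13 (key step).** The benzylic copper intermediate may fail to substitute and instead be protonated or lose hydride. Base-induced E2 loss of methanesulfonate toward the benzylic C3 hydrogens may also outrun borylcupration. Both follow from the same causes: a 4-exo displacement at a secondary carbon is slow, and the nucleophile is a crowded benzylic copper flanked by the ketal. Addition on the wrong alkene face is unproductive for the same reason.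

Fallback (known chemistry, sets out from 10, returns at 28): cross-metathesis of 10 with 2-methylbut-2-ene (second-generation Grubbs catalyst) gives 7-methoxy-2,2-dimethyl-6-(3-methylbut-2-enyl)-4-oxochroman-5-yl triflate F1. Suzuki–Miyaura coupling (Pd(OAc)2, SPhos, K3PO4) with (E)-2-[3,4-bis(pivaloyloxy)phenyl]vinylboronic acid pinacol ester F2, itself made from 27 and vinylboronic acid pinacol ester by a Mizoroki–Heck reaction, gives ortho-prenyl stilbene F3. Triplet sensitisation ([Ir(dF(CF3)ppy)2(dtbbpy)]PF6, blue light) then effects the intramolecular [2+2] photocycloaddition of this 1,6-diene. The C7b–C2a bond forms first (five-membered ring; diradical benzylic at C1 and tertiary at C2), then C1–C2, giving the straight cis-fused adduct with the aryl group on the convex face. The stereochemical relay is lost: the product is 28 together with its mirror image ent-28 F4, and separation on a chiral stationary phase is needed to return to 28.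

**Step 12 (ketalisation).** The carbonyl is conjugated with an ortho and a para oxygen and is peri to the ring alkene, so ketal formation may stall, or the strained, very acid-labile dioxolane may be lost during isolation.

Fallback (sets out from 20, returns at 24): mask the ketone by enolisation instead of carbonyl addition. TBSOTf/Et3N gives the 4′-(tert-butyldimethylsilyloxy)-2H-chromene mesylate F5, whose trisubstituted, oxygenated alkene should be far less reactive toward the copper boryl species than the ring styrene. The conditions of step 13 give the silyl enol ether boronate F6, and the dilute acid of step 14 releases keto boronate 24.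

**Step 16 (nickel/photoredox arylation).** The C1 radical is secondary and flanked by CMe2, so capture by nickel may be slow. Reduction, or fragmentation of the strained radical by scission of the C2a–C7b bond back to a ring styrene, may then compete.

Fallback (sets out from 25, returns at 28; no new compound, F0): a two-electron Suzuki–Miyaura coupling of 25 with 27 (Pd(OAc)2, di(1-adamantyl)-n-butylphosphine, Cs2CO3, toluene/H2O, 100 °C), the known coupling type for cyclobutyltrifluoroborates. The C–B bond is transferred to divalent palladium, expected with retention, and no free radical is formed. Any pivalate lost to the aqueous base is restored with pivaloyl chloride/Et3N before isolation.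

**Step 9 (asymmetric prenylation).** The ortho-vinyl arylacetaldehyde 13 may be consumed by self-condensation or carbonyl-ene closure onto the vinyl group before it meets the borane. Incomplete conversion of Grignard reagent 15 into borane 16 would erode the enantiomeric purity on which every later stereocentre depends.

Fallback (sets out from 12, returns at 18): periodate cleavage followed in the same flask by NaBH4 gives 6-(2-hydroxyethyl)-7-methoxy-2,2-dimethyl-5-vinylchroman-4-one F7, so the aldehyde is never handled. Iridium-catalysed transfer-hydrogenative tert-prenylation of this primary alcohol with 3-methylbuta-1,2-diene then gives 18. The catalyst is a cyclometallated complex from [Ir(cod)Cl]2, the SEGPHOS enantiomer that gives the (S)-carbinol, a nitrobenzoic acid and Cs2CO3; the aldehyde is generated and consumed at the metal.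

## Further compounds

F1 | step 13 | 7-methoxy-2,2-dimethyl-6-(3-methylbut-2-enyl)-4-oxochroman-5-yl trifluoromethanesulfonate | COc1cc2OC(C)(C)CC(=O)c2c(OS(=O)(=O)C(F)(F)F)c1CC=C(C)C
F2 | step 13 | (E)-2-[3,4-bis(pivaloyloxy)phenyl]vinylboronic acid pinacol ester | CC(C)(C)C(=O)Oc1ccc(/C=C/B2OC(C)(C)C(C)(C)O2)cc1OC(=O)C(C)(C)C
F3 | step 13 | 5-[(E)-2-(3,4-bis(pivaloyloxy)phenyl)vinyl]-7-methoxy-2,2-dimethyl-6-(3-methylbut-2-enyl)chroman-4-one | COc1cc2OC(C)(C)CC(=O)c2c(/C=C/c2ccc(OC(=O)C(C)(C)C)c(OC(=O)C(C)(C)C)c2)c1CC=C(C)C
F4 | step 13 | ent-28, (1R,2aR,7bS)-1-[3,4-bis(pivaloyloxy)phenyl]cyclobuta[a]indane chromanone | COc1cc2c(c3c1C[C@@H]1[C@H]3[C@@H](c3ccc(OC(=O)C(C)(C)C)c(OC(=O)C(C)(C)C)c3)C1(C)C)C(=O)CC(C)(C)O2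
F5 | step 12 | (2aS)-benzocycloheptenyl methanesulfonate, 4′-(tert-butyldimethylsilyloxy)-2H-chromene | COc1cc2c(c3c1C[C@H](OS(C)(=O)=O)C(C)(C)C=C3)C(O[Si](C)(C)C(C)(C)C)=CC(C)(C)O2
F6 | step 12 | (1S,2aS,7bS)-cyclobuta[a]indane C1 pinacol boronate, 4′-(tert-butyldimethylsilyloxy)-2H-chromene | COc1cc2c(c3c1C[C@H]1[C@@H]3[C@H](B3OC(C)(C)C(C)(C)O3)C1(C)C)C(O[Si](C)(C)C(C)(C)C)=CC(C)(C)O2
F0 | step 16 | none | none
F7 | step 9 | 6-(2-hydroxyethyl)-7-methoxy-2,2-dimethyl-5-vinylchroman-4-one | COc1cc2OC(C)(C)CC(=O)c2c(C=C)c1CCO
A1 | alternative 1 | resorcylate-fused cyclobuta[a]indane (methyl ester at C7, hydroxyls at C4 and C6, bis-MOM catechol) | Oc1cc(O)c(C(=O)OC)c3c1C[C@H]1[C@@H]3[C@H](c3ccc(OCOC)c(OCOC)c3)C1(C)C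
A2 | alternative 1 | cis-bicyclo[3.2.0]heptanone with a methyl 3,5-dioxo ester chain on C3a | COC(=O)CC(=O)CC(=O)C1C[C@H]2[C@@H](C1=O)[C@H](c1ccc(OCOC)c(OCOC)c1)C2(C)C
A3 | alternative 2 | all-cis tetracycle with a methyl ester on C1 | COc1cc2c(c3c1C[C@H]1[C@@H]3[C@@H](C(=O)OC)C1(C)C)C=CC(C)(C)O2
A4 | alternative 2 | chromenyl triflate carrying the cis-cyclobutane ester through C3 | COc1cc2OC(C)(C)C=Cc2c(OS(=O)(=O)C(F)(F)F)c1C[C@H]1C[C@@H](C(=O)OC)C1(C)C
A5 | alternative 3 | cyclobutane methyl ester (ester on C2a cis to ring A, aryl groups trans) | COC(=O)[C@H]1[C@@H](c2cc(OC)cc3OC(C)(C)C=Cc23)[C@H](c2ccc(OCOC)c(OCOC)c2)C1(C)C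
A6 | alternative 3 | trans-3,4-diaryl-5-diazo-2,2-dimethylcyclopentanone | [N-]=[N+]=C1C(=O)C(C)(C)[C@@H](c2ccc(OCOC)c(OCOC)c2)[C@@H]1c1cc(OC)cc2OC(C)(C)C=Cc12
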